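## The problem

Germacrane numbering is used throughout: C6 is the lactone CH–O, C7 the tertiary carbinol, C8 carries the angelate, C9 the free hydroxyl, C10 the methyl C14, then C1, C2, C3, C4 (methyl C15) and C5; C11 carries the exocyclic methylene C13 and C12 is the lactone carbonyl.

Target 35 is a ten-membered (1(10)Z,4E)-cyclodecadiene, cis-fused across C6–C7 to an α-methylene-γ-butyrolactone, with four contiguous stereocentres (6S,7R,8S,9R). The ring holds a 1,5-diene with one Z and one E trisubstituted alkene. It is strained, open to Cope rearrangement on heating and to transannular cyclization in acid, so it should be made late and under mild conditions. C7 is a fully substituted carbinol flanked by the oxygenated carbons C6 and C8, and no reagent-controlled method reaches such a centre inside a medium ring. C8 and C9 form a syn-diol pair that an auxiliary-controlled glycolate aldol can fix at the outset; these two centres are then the only handle for setting C6 and C7. The exocyclic acrylate is a Michael acceptor, and the angelate isomerizes to the tiglate under base or nucleophilic catalysis. Both must therefore appear after all strongly basic steps, and O8 must be distinguishable from O7 and O9 at the end. The enabling feature is seen when the lactone is opened: O6–C6–C7–C11(=C13) is a homoallylic alcohol whose carbinol carbon C6 is also allylic to C4=C5. This is the retron of a [2,3]-Wittig shift of an ether oxygen bridging C6 and C13, and if C7 begins as the oxygen-bearing end of a C7=C11 enol ether, the same shift creates the tertiary carbinol.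

## Retrosynthesis

**Ester and silyl ether (35 ⇒ 34 ⇒ 31 + 32).** The O8–acyl bond and the O9–Si bond are cut last. Putting the angelate on after every basic step avoids tiglate formation. In diol 31 the only acylable hydroxyl is the secondary O8, because O7 is tertiary and O9 is silylated. The forward esterification of 31 with angelic acid 32 must not isomerize the Z alkene of the acid.

**Acetals and lactone (31 ⇒ 29 ⇒ 27 ⇒ 26).** Both methoxymethyl groups are removed from lactone 29 in one operation. The lactone acyl bond C12–O6 is then cut and C12 taken back to the alcohol level. Diol 27 has a primary allylic C12 hydroxyl placed 1,4 to the C6 hydroxyl; it comes from 26 by selective loss of the primary silyl group. Cutting here rather than carrying C12 as an ester keeps every base-sensitive carbonyl out of the organolithium step. The forward oxidation has to pick the primary alcohol and stop at the lactone.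

**Ring contraction (26 ⇒ 25).** The C6–C7 bond is cut and the oxygen of C6 is reconnected to C13, giving the thirteen-membered diallylic ether 25 with a C7=C11 enol ether. This one cut removes the ten-membered ring, the quaternary carbinol and two stereocentres, which no neighbouring cut does. The forward shift needs deprotonation at C6 only and attack on one face of a tetrasubstituted enol ether. The enol ether geometry is not a free choice. In the favoured envelope, with the C5 vinyl carbon exo, the cis ring fusion (H6 syn to O7) results only if the oxymethylene C13 is cis to C8, that is, the Z isomer. The E isomer would lead through the same envelope to the trans-fused diastereomer.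

**Ether (25 ⇒ 24 ⇒ 23).** The C6–O bond is cut to diol chloride 23, in which the primary C13 alkoxide displaces a primary allylic chloride. The polarity is fixed, because a leaving group on C13 would sit γ to the enol ether oxygen and ionize. Silylation of O9 follows ring closure (24 to 25). The free C9 hydroxyl of 23 could only close a nine-membered ring containing the E alkene.

**Lactone template (23 ⇒ 22 ⇒ 21 ⇒ 20 ⇒ 19).** The Z tetrasubstituted enol ether cannot be made reliably from an open-chain β-dicarbonyl. C13 is therefore taken back to a lactone carbonyl bound to O9. In dihydropyranone 20 the ring forces C13 cis to C8 and the silyloxymethyl carbon C12 cis to O7. Reduction of 22 opens the ring to 23 with the geometry intact. Before that, the C6 ether of 20 is exchanged for chloride through 21, while the enol ether is still an unreactive vinylogous carbonate. Enol 19 is the O-alkylation precursor of 20.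

**C7–C11 bond (19 ⇒ 18 ⇒ 16 + 17).** The β-keto lactone 19 is cut between C7 and C11 (Dieckmann retron) to ester 18, which is the O9 ester of Weinreb amide 16 with 3-silyloxypropanoic acid 17. The intramolecular Claisen is preferred to an intermolecular one because it uses the free aldol hydroxyl directly and builds the template ring in the same step. It needs enolization of the ester in preference to C8.

**C8–C9 bond (16 ⇒ 15 ⇒ 9 + 13; 13 ⇒ 10 + 11).** The syn-glycolate aldol retron gives Z enal 9 and glycolyl imide 13, made from oxazolidinone 10 and acid 11. This cut sets both early stereocentres in one step with known facial control and puts the methoxymethyl group on O8 from the start.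

**C1=C10 alkene and C1–C6 chain (9 ⇒ 8 ⇒ 7 ⇒ 5 + 6; 5 ⇒ 3 ⇒ 2 ⇒ 1).** The Z trisubstituted alkene is cut by a Still–Gennari retron to aldehyde 5 and phosphonate 6. Aldehyde 5 is geraniol 1 shortened at its distal alkene (through ether 2 and epoxide 3), so the E C4=C5 alkene and C15 are bought.

## Roads not taken

**Alternative 1:** The cut is the C7–C11 bond, made last. A nucleophilic catalyst (quinuclidine or trimethylphosphine) would add to the O6 acrylate of the ten-membered ketone A2, and the resulting enolate would close onto the C7 ketone (intramolecular Morita–Baylis–Hillman). This gives lactone A1 with the C11–C7 bond, the tertiary carbinol and the five-membered ring in one step; desilylation then gives 35.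
- Merits: it is the shortest endgame of all the plans. There is no redox change at C12 and no protecting group on O7, and the angelate is already in place.
- Weak points: ketones are poor acceptors in this reaction, and this one is hindered and sits in a medium ring. Both α-carbons carry acyloxy groups, so the basic catalyst can cause enolization, epimerization or β-elimination, and it can isomerize the angelate. The C7 face is chosen by ring conformation alone. Ketone A2 also presupposes a ten-membered α,α'-dioxygenated ketone, so the ring problem is only moved earlier.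
- Comparison: this road is better in steps after the key event and rests on a known reaction class. The chosen plan sets against it that ring, C6–C7 bond and both new stereocentres come from one event, and that no enolizable ketone or angelate ever meets base.

**Alternative 2:** The cut is through both ring alkenes at once. Flash thermolysis of the cis,anti,cis-tricyclo[4.4.0.0(2,5)]decanone A4 would break the central and one outer cyclobutane bond (C1–C4 and C5–C10) and open the six-membered ring to dienone A3.
- Merits: ring strain drives formation of the medium ring, no dilution is needed, and both trisubstituted alkenes come from ring-fusion stereochemistry.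
- Weak points: the product is a 1,5-diene that can undergo Cope rearrangement to a divinylcyclohexane at the thermolysis temperature. Which alkene becomes Z depends on a stepwise diradical path. A3 also lacks C11 to C13 and the quaternary centre: C7 is a secondary ether. Deprotection, oxidation, stereoselective addition of the three-carbon unit to a medium-ring ketone and reduction of the C9 ketone would still follow.
- Comparison: this road is better at making the ring itself. The chosen plan sets against it that after its key step all four stereocentres and all fifteen skeletal carbons are in place.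

**Alternative 3:** The cut is the C1–C2 bond. Hydroboration of the terminal alkene of open-chain vinyl iodide A6 with 9-borabicyclo[3.3.1]nonane, then coupling with PdCl2(dppf) and Cs2CO3 at high dilution (B-alkyl Suzuki macrocyclization), would give carbocycle A5.
- Merits: the key reaction is fully precedented, the Z vinyl iodide geometry is retained, and A5 has the same oxidation pattern as 27.
- Weak points: an end-to-end closure of a ten-membered ring pays the full transannular strain. The borane must select the terminal alkene of a 1,3-diene in the presence of the 1,1-disubstituted C11=C13 alkene. The acyclic chain A6 already needs the quaternary C7 carbinol between two oxygenated stereocentres, set by a separate ketone addition.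
- Comparison: this road is better on precedent for the key step. The chosen plan sets against it that the ring closes through a five-membered transition state inside a larger, easily made ring, and that C6 and C7 are made in that same step instead of beforehand.

Key step: step 18

Assumption: 2-(methoxymethoxy)acetic acid 11 and 3-[(tert-butyldimethylsilyl)oxy]propanoic acid 17 are treated as purchasable; if not stocked, each is two routine steps (etherification, saponification) from ethyl glycolate or methyl 3-hydroxypropanoate.

## Route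

Step 1
Reactants: 1 geraniol
Product: 2 geranyl 4-methoxybenzyl ether
Conditions: NaH, 4-MeOC6H4CH2Cl, n-Bu4NI (cat.), THF/DMF, 0 °C → rt
Reagents that add atoms: 4-methoxybenzyl chloride, COc1ccc(CCl)cc1
Why: Williamson etherification of the primary allylic alkoxide; the ether survives all basic, reductive and Lewis acidic steps up to step 13 and is the only group later removed by oxidation.

Step 2
Reactants: 2 geranyl 4-methoxybenzyl ether
Product: 3 6,7-epoxygeranyl 4-methoxybenzyl ether (racemic)
Conditions: mCPBA, NaHCO3, CH2Cl2, −20 → 0 °C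
Reagents that add atoms: 3-chloroperoxybenzoic acid, OOC(=O)c1cccc(Cl)c1
Why: Prilezhaev epoxidation is selective for the distal, more electron-rich trisubstituted alkene because the 2,3-alkene is deactivated by the allylic oxygen; the racemic epoxide centre is destroyed in step 3.

Step 3
Reactants: 3 6,7-epoxygeranyl 4-methoxybenzyl ether
Product: 5 (4E)-6-[(4-methoxybenzyl)oxy]-4-methylhex-4-enal, via diol 4 (not isolated)
Conditions: H5IO6, THF/H2O, 0 °C
Reagents that add atoms: none
Why: Periodic acid hydrolyses the epoxide to the vicinal diol and cleaves it (glycol cleavage) to the C1 aldehyde, whose oxygen is the former epoxide oxygen; the allylic ether and the E alkene are untouched.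

Step 4
Reactants: 5 (4E)-6-[(4-methoxybenzyl)oxy]-4-methylhex-4-enal; 6 ethyl 2-[bis(2,2,2-trifluoroethoxy)phosphoryl]propanoate
Product: 7 ethyl (2Z,6E)-8-[(4-methoxybenzyl)oxy]-2,6-dimethylocta-2,6-dienoate
Conditions: 6, KN(SiMe3)2, 18-crown-6, THF, −78 °C; then 5
Reagents that add atoms: none
Why: Still–Gennari olefination: the electron-poor phosphonate under dissociating conditions eliminates from the kinetic adduct and gives the Z trisubstituted enoate that becomes the C1=C10 alkene.

Step 5
Reactants: 7 ethyl (2Z,6E)-8-[(4-methoxybenzyl)oxy]-2,6-dimethylocta-2,6-dienoate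
Product: 8 (2Z,6E)-8-[(4-methoxybenzyl)oxy]-2,6-dimethylocta-2,6-dien-1-ol
Conditions: i-Bu2AlH, CH2Cl2, −78 °C; aq. potassium sodium tartrate
Reagents that add atoms: none
Why: 1,2-Reduction of the conjugated ester at low temperature gives the allylic alcohol without touching the Z alkene.

Step 6
Reactants: 8 (2Z,6E)-8-[(4-methoxybenzyl)oxy]-2,6-dimethylocta-2,6-dien-1-ol
Product: 9 (2Z,6E)-8-[(4-methoxybenzyl)oxy]-2,6-dimethylocta-2,6-dienal
Conditions: Dess–Martin periodinane, NaHCO3, CH2Cl2, 0 °C
Reagents that add atoms: none
Why: Dess–Martin oxidation under bicarbonate buffer is neutral and fast, so the Z α-methyl enal should form without Z to E isomerization; it is used directly.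

Step 7
Reactants: 10 (4S)-4-benzyl-1,3-oxazolidin-2-one; 11 2-(methoxymethoxy)acetic acid
Product: 13 (4S)-4-benzyl-3-[(methoxymethoxy)acetyl]-1,3-oxazolidin-2-one, via mixed anhydride 12 (not isolated)
Conditions: 11, t-BuCOCl, Et3N, THF, −20 °C; then LiCl, 10, −20 °C → rt
Reagents that add atoms: none
Why: N-Acylation of the oxazolidinone through the mixed pivalic anhydride avoids an acid chloride, whose preparation would endanger the acetal.

Step 8
Reactants: 9 (2Z,6E)-8-[(4-methoxybenzyl)oxy]-2,6-dimethylocta-2,6-dienal; 13 (4S)-4-benzyl-3-[(methoxymethoxy)acetyl]-1,3-oxazolidin-2-one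
Product: 15 (4S)-4-benzyl-3-[(2S,3R,4Z,8E)-3-hydroxy-10-[(4-methoxybenzyl)oxy]-2-(methoxymethoxy)-4,8-dimethyldeca-4,8-dienoyl]-1,3-oxazolidin-2-one, via boron enolate 14 (not isolated)
Conditions: 13, Bu2BOTf, Et3N, CH2Cl2, −78 → 0 °C; 9, −78 → 0 °C; pH 7 buffer, MeOH, H2O2
Reagents that add atoms: none
Why: Evans syn-glycolate aldol: the Z boron enolate reacts through a chair Zimmerman–Traxler transition state on the face away from the benzyl group, which sets C8 and C9 syn as 2S,3R (8S,9R of the target).

Step 9
Reactants: 15 aldol adduct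
Product: 16 (2S,3R,4Z,8E)-3-hydroxy-N-methoxy-10-[(4-methoxybenzyl)oxy]-2-(methoxymethoxy)-N,4,8-trimethyldeca-4,8-dienamide
Conditions: MeNH(OMe)·HCl, AlMe3, CH2Cl2, −20 → 0 °C; aq. potassium sodium tartrate
Reagents that add atoms: N,O-dimethylhydroxylamine hydrochloride, CNOC.Cl
Why: Aluminium amide transamination to the Weinreb amide works on syn-aldol adducts with a free β-hydroxyl, frees the auxiliary, and leaves a C7 acyl group that takes one carbon nucleophile and is far less acidic at C8 than the imide.

Step 10
Reactants: 16 Weinreb amide; 17 3-[(tert-butyldimethylsilyl)oxy]propanoic acid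
Product: 18 O9 ester of 16 with 17
Conditions: 17, EDC·HCl, 4-(dimethylamino)pyridine, CH2Cl2, 0 °C → rt
Reagents that add atoms: none
Why: Steglich esterification of the secondary allylic alcohol; the ester brings in C13 (its carbonyl), C11 and C12 and ties C13 to O9.

Step 11
Reactants: 18 O9 ester
Product: 19 (5S,6R)-3-{[(tert-butyldimethylsilyl)oxy]methyl}-4-hydroxy-6-{(2Z,6E)-8-[(4-methoxybenzyl)oxy]-6-methylocta-2,6-dien-2-yl}-5-(methoxymethoxy)-5,6-dihydro-2H-pyran-2-one
Conditions: LiN(i-Pr)2, THF, −78 → −40 °C; aq. NH4Cl
Reagents that add atoms: none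
Why: Dieckmann-type intramolecular Claisen condensation: the ester is enolized in preference to the α-alkoxy amide, the enolate closes 6-exo-trig onto the Weinreb carbonyl, and the chelated adduct collapses on work-up to the β-keto δ-lactone, isolated as its enol; the dicarbonyl enolizes toward C11, so C8 is not epimerized.

Step 12
Reactants: 19 enol lactone
Product: 20 (5S,6R)-3-{[(tert-butyldimethylsilyl)oxy]methyl}-6-{(2Z,6E)-8-[(4-methoxybenzyl)oxy]-6-methylocta-2,6-dien-2-yl}-4,5-bis(methoxymethoxy)-5,6-dihydro-2H-pyran-2-one
Conditions: MeOCH2Cl, i-Pr2NEt, CH2Cl2, 0 °C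
Reagents that add atoms: chloromethyl methyl ether, COCCl
Why: O-Alkylation of the vinylogous acid with a hard electrophile gives the 4-alkoxy-5,6-dihydropyran-2-one, as in the known O-methylation of such enols; the six-membered ring fixes C13 cis to C8 and C12 cis to O7.

Step 13
Reactants: 20 bis(methoxymethyl) lactone
Product: 21 (5S,6R)-3-{[(tert-butyldimethylsilyl)oxy]methyl}-6-[(2Z,6E)-8-hydroxy-6-methylocta-2,6-dien-2-yl]-4,5-bis(methoxymethoxy)-5,6-dihydro-2H-pyran-2-one
Conditions: DDQ, CH2Cl2/pH 7 buffer, 0 °C
Reagents that add atoms: none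
Why: Oxidative cleavage of the 4-methoxybenzyl ether through its benzylic cation; at this stage the enol ether is an electron-poor vinylogous carbonate and the silyl and acetal groups are inert.

Step 14
Reactants: 21 allylic alcohol
Product: 22 (5S,6R)-3-{[(tert-butyldimethylsilyl)oxy]methyl}-6-[(2Z,6E)-8-chloro-6-methylocta-2,6-dien-2-yl]-4,5-bis(methoxymethoxy)-5,6-dihydro-2H-pyran-2-one
Conditions: MeSO2Cl, LiCl, 2,4,6-collidine, DMF, 0 °C
Reagents that add atoms: lithium chloride, [Li+].[Cl-]
Why: Mesylation with in situ chloride displacement converts primary allylic alcohols to primary allylic chlorides without allylic transposition or loss of the E geometry.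

Step 15
Reactants: 22 allylic chloride lactone
Product: 23 (2Z,4S,5R,6Z,10E)-2-{[(tert-butyldimethylsilyl)oxy]methyl}-12-chloro-3,4-bis(methoxymethoxy)-6,10-dimethyldodeca-2,6,10-triene-1,5-diol
Conditions: i-Bu2AlH (excess), CH2Cl2, −78 → −20 °C; aq. potassium sodium tartrate
Reagents that add atoms: none
Why: 1,2-Hydride reduction of the unsaturated lactone through the lactol opens the ring to the Z allylic diol with the enol ether geometry intact; the allylic chloride is inert to this hydride and the non-acidic work-up protects the γ-alkoxy allylic alcohol from ionization.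

Step 16
Reactants: 23 diol chloride
Product: 24 (3Z,5S,6R,7Z,11E)-3-{[(tert-butyldimethylsilyl)oxy]methyl}-4,5-bis(methoxymethoxy)-7,11-dimethyl-1-oxacyclotrideca-3,7,11-trien-6-ol
Conditions: NaH, 15-crown-5, THF, 45 °C, slow addition, 0.002 M
Reagents that add atoms: none
Why: Williamson macro-etherification at high dilution, the ring closure known for thirteen-membered diallylic ethers: the primary C13 alkoxide displaces the primary allylic chloride by SN2, while the secondary C9 alkoxide would have to close a nine-membered ring containing the E alkene.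

Step 17
Reactants: 24 macrocyclic alcohol
Product: 25 (3Z,5S,6R,7Z,11E)-6-[(tert-butyldimethylsilyl)oxy]-3-{[(tert-butyldimethylsilyl)oxy]methyl}-4,5-bis(methoxymethoxy)-7,11-dimethyl-1-oxacyclotrideca-3,7,11-triene
Conditions: t-BuMe2SiCl, imidazole, 4-(dimethylamino)pyridine (cat.), DMF, rt
Reagents that add atoms: tert-butyldimethylsilyl chloride, CC(C)(C)[Si](C)(C)Cl
Why: Silylation of the remaining secondary allylic alcohol under basic conditions free of Lewis acid, which leave the enol ether and the allylic ethers intact.

Step 18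
Reactants: 25 thirteen-membered diallylic ether
Product: 26 (1S,2E,6Z,8R,9S,10R)-8-[(tert-butyldimethylsilyl)oxy]-10-{3-[(tert-butyldimethylsilyl)oxy]prop-1-en-2-yl}-9,10-bis(methoxymethoxy)-3,7-dimethylcyclodeca-2,6-dien-1-ol
Conditions: s-BuLi, THF, −78 → −30 °C; aq. NH4Cl
Reagents that add atoms: none
Why: Proposed new method: s-BuLi should remove a proton from C6, the one methylene that is both α to the ring oxygen and allylic to an ordinary trisubstituted alkene, and the α-oxy allyllithium then attacks C7 of the enol ether suprafacially through a five-membered envelope (C6, O, C13, C11, C7) while the O–C13 bond breaks, so that the C6–C7 bond, the C11=C13 methylene and the C6 alkoxide arise in one concerted [2,3]-sigmatropic shift. The closest known reaction type is the [2,3]-Wittig ring contraction of thirteen-membered diallylic ethers to ten-membered germacrane carbocycles and, for the quaternary centre, the acyclic [2,3]-Wittig shift onto γ,γ-disubstituted allyl termini; not yet shown is a fully substituted terminus carrying an alkoxy group, which raises the acceptor π* level and crowds the bond-forming carbon, so the argument is that a concerted five-membered transition state held inside the ring still outruns the radical [1,2] pathway at low temperature. The ten-membered carbocycle closes by transannular contraction of the thirteen-membered ring (O, C13 and C11 leave the ring), not by end-to-end cyclization, so no dilution is needed. C6 and C7 are set relative to each other by the Z enol ether (C13 cis to C8, fixed since step 12) together with an envelope in which the C5 vinyl carbon is exo, away from the C12 substituent on the central carbon C11; this places H6 syn to O7, as the cis-fused lactone requires. Their absolute sense is set by C8: allylic 1,3-strain against C13 holds H8 in the plane of the enol ether, the 8-O-methoxymethyl group covers one face and the ring tether through C9 delivers C6 to the other, which corresponds to 6S,7R. The step needs deprotonation at C6 and not at C13, C12, C8 or C9: the other allyl anions would place charge on the oxygen-bearing C7 of a tetrasubstituted alkene or require removal of a tertiary hydrogen, and both should be slower. It also needs the shift to beat β-elimination and [1,2]-shift, which is why the anion is generated and left to rearrange below −30 °C.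

Step 19
Reactants: 26 ring-contracted alcohol
Product: 27 (1S,2E,6Z,8R,9S,10R)-8-[(tert-butyldimethylsilyl)oxy]-10-(3-hydroxyprop-1-en-2-yl)-9,10-bis(methoxymethoxy)-3,7-dimethylcyclodeca-2,6-dien-1-ol
Conditions: HF·pyridine, pyridine, THF, 0 °C
Reagents that add atoms: none
Why: Selective desilylation: buffered HF·pyridine cleaves the primary allylic silyl ether much faster than the secondary one at C9, which is flanked by C8 and the substituted C10; the buffer protects the tertiary allylic acetal and the diene.

Step 20
Reactants: 27 diol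
Product: 29 (1(10)Z,4E,6S,7R,8S,9R)-9-[(tert-butyldimethylsilyl)oxy]-7,8-bis(methoxymethoxy)germacra-1(10),4,11(13)-trien-12,6-olide, via lactol 28 (not isolated)
Conditions: 2,2,6,6-tetramethylpiperidin-1-oxyl (cat.), PhI(OAc)2, CH2Cl2, rt
Reagents that add atoms: none
Why: Oxoammonium oxidation is selective for the primary allylic alcohol; the enal is trapped by the C6 hydroxyl as a five-membered lactol, which is oxidized in the same flask to the α-methylene-γ-butyrolactone (oxidative lactonization of a 1,4-diol).

Step 21
Reactants: 29 bis(methoxymethyl) lactone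
Product: 31 (1(10)Z,4E,6S,7S,8S,9R)-9-[(tert-butyldimethylsilyl)oxy]-7,8-dihydroxygermacra-1(10),4,11(13)-trien-12,6-olide, via bis(bromomethyl) ether 30 (not isolated)
Conditions: Me2BBr, CH2Cl2, −78 °C; then THF, aq. NaHCO3
Reagents that add atoms: none
Why: Lewis acid acetal cleavage: the borane coordinates the acetal oxygens and bromide attacks the OCH2O carbon at −78 °C, giving bromomethyl ethers that hydrolyse on bicarbonate work-up; silyl ethers and esters are known to tolerate these conditions, and the C7 descriptor changes only because the priorities at C7 change.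

Step 22
Reactants: 31 7,8-diol; 32 angelic acid
Product: 34 (1(10)Z,4E,6S,7R,8S,9R)-8-(angeloyloxy)-9-[(tert-butyldimethylsilyl)oxy]-7-hydroxygermacra-1(10),4,11(13)-trien-12,6-olide, via mixed anhydride 33 (not isolated)
Conditions: 32, 2,4,6-Cl3C6H2COCl, Et3N, toluene, rt; then 31, 75 °C
Reagents that add atoms: none
Why: Yamaguchi esterification through the mixed anhydride acylates the secondary C8 hydroxyl and not the tertiary C7 hydroxyl; run without a nucleophilic catalyst it is the established way to make angelates without isomerization to the tiglate.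

Step 23
Reactants: 34 silyl ether of the target
Product: 35 (1(10)Z,4E,6S,7R,8S,9R)-8-(angeloyloxy)-7,9-dihydroxygermacra-1(10),4,11(13)-trien-12,6-olide
Conditions: HF·pyridine, THF, 0 °C → rt
Reagents that add atoms: none
Why: Desilylation under mildly acidic fluoride conditions frees the C9 hydroxyl without acyl migration, tiglate formation or conjugate addition to the α-methylene lactone.

## Compound list

1 | geraniol, (2E)-3,7-dimethylocta-2,6-dien-1-ol | CC(C)=CCC/C(C)=C/CO | starting material
2 | geranyl 4-methoxybenzyl ether | CC(C)=CCC/C(C)=C/COCc1ccc(OC)cc1 | intermediate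
3 | 3-{(3E)-5-[(4-methoxybenzyl)oxy]-3-methylpent-3-en-1-yl}-2,2-dimethyloxirane (racemic) | CC1(C)OC1CC/C(C)=C/COCc1ccc(OC)cc1 | intermediate
4 | (6E)-8-[(4-methoxybenzyl)oxy]-2,6-dimethyloct-6-ene-2,3-diol (racemic, not isolated) | CC(C)(O)C(O)CC/C(C)=C/COCc1ccc(OC)cc1 | intermediate
5 | (4E)-6-[(4-methoxybenzyl)oxy]-4-methylhex-4-enal | O=CCC/C(C)=C/COCc1ccc(OC)cc1 | intermediate
6 | ethyl 2-[bis(2,2,2-trifluoroethoxy)phosphoryl]propanoate (racemic) | CCOC(=O)C(C)P(=O)(OCC(F)(F)F)OCC(F)(F)F | starting material
7 | ethyl (2Z,6E)-8-[(4-methoxybenzyl)oxy]-2,6-dimethylocta-2,6-dienoate | CCOC(=O)/C(C)=C\CC/C(C)=C/COCc1ccc(OC)cc1 | intermediate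
8 | (2Z,6E)-8-[(4-methoxybenzyl)oxy]-2,6-dimethylocta-2,6-dien-1-ol | OC/C(C)=C\CC/C(C)=C/COCc1ccc(OC)cc1 | intermediate
9 | (2Z,6E)-8-[(4-methoxybenzyl)oxy]-2,6-dimethylocta-2,6-dienal | O=C/C(C)=C\CC/C(C)=C/COCc1ccc(OC)cc1 | intermediate
10 | (4S)-4-benzyl-1,3-oxazolidin-2-one | O=C1N[C@@H](Cc2ccccc2)CO1 | starting material
11 | 2-(methoxymethoxy)acetic acid | COCOCC(=O)O | starting material
12 | 2-(methoxymethoxy)acetic pivalic anhydride (not isolated) | COCOCC(=O)OC(=O)C(C)(C)C | intermediate
13 | (4S)-4-benzyl-3-[(methoxymethoxy)acetyl]-1,3-oxazolidin-2-one | COCOCC(=O)N1C(=O)OC[C@@H]1Cc1ccccc1 | intermediate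
14 | Z dibutylboron enolate of 13 (not isolated) | CCCCB(CCCC)O/C(=C\OCOC)N1C(=O)OC[C@@H]1Cc1ccccc1 | intermediate
15 | (4S)-4-benzyl-3-[(2S,3R,4Z,8E)-3-hydroxy-10-[(4-methoxybenzyl)oxy]-2-(methoxymethoxy)-4,8-dimethyldeca-4,8-dienoyl]-1,3-oxazolidin-2-one | COc1ccc(COC/C=C(\C)CC/C=C(/C)[C@@H](O)[C@H](OCOC)C(=O)N2C(=O)OC[C@@H]2Cc2ccccc2)cc1 | intermediate
16 | (2S,3R,4Z,8E)-3-hydroxy-N-methoxy-10-[(4-methoxybenzyl)oxy]-2-(methoxymethoxy)-N,4,8-trimethyldeca-4,8-dienamide | COc1ccc(COC/C=C(\C)CC/C=C(/C)[C@@H](O)[C@H](OCOC)C(=O)N(C)OC)cc1 | intermediate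
17 | 3-[(tert-butyldimethylsilyl)oxy]propanoic acid | CC(C)(C)[Si](C)(C)OCCC(=O)O | starting material
18 | (2S,3R,4Z,8E)-1-[methoxy(methyl)amino]-10-[(4-methoxybenzyl)oxy]-2-(methoxymethoxy)-4,8-dimethyl-1-oxodeca-4,8-dien-3-yl 3-[(tert-butyldimethylsilyl)oxy]propanoate | COc1ccc(COC/C=C(\C)CC/C=C(/C)[C@@H](OC(=O)CCO[Si](C)(C)C(C)(C)C)[C@H](OCOC)C(=O)N(C)OC)cc1 | intermediate
19 | (5S,6R)-3-{[(tert-butyldimethylsilyl)oxy]methyl}-4-hydroxy-6-{(2Z,6E)-8-[(4-methoxybenzyl)oxy]-6-methylocta-2,6-dien-2-yl}-5-(methoxymethoxy)-5,6-dihydro-2H-pyran-2-one | COc1ccc(COC/C=C(\C)CC/C=C(/C)[C@H]2OC(=O)C(CO[Si](C)(C)C(C)(C)C)=C(O)[C@H]2OCOC)cc1 | intermediate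
20 | (5S,6R)-3-{[(tert-butyldimethylsilyl)oxy]methyl}-6-{(2Z,6E)-8-[(4-methoxybenzyl)oxy]-6-methylocta-2,6-dien-2-yl}-4,5-bis(methoxymethoxy)-5,6-dihydro-2H-pyran-2-one | COc1ccc(COC/C=C(\C)CC/C=C(/C)[C@H]2OC(=O)C(CO[Si](C)(C)C(C)(C)C)=C(OCOC)[C@H]2OCOC)cc1 | intermediate
21 | (5S,6R)-3-{[(tert-butyldimethylsilyl)oxy]methyl}-6-[(2Z,6E)-8-hydroxy-6-methylocta-2,6-dien-2-yl]-4,5-bis(methoxymethoxy)-5,6-dihydro-2H-pyran-2-one | OC/C=C(\C)CC/C=C(/C)[C@H]1OC(=O)C(CO[Si](C)(C)C(C)(C)C)=C(OCOC)[C@H]1OCOC | intermediate
22 | (5S,6R)-3-{[(tert-butyldimethylsilyl)oxy]methyl}-6-[(2Z,6E)-8-chloro-6-methylocta-2,6-dien-2-yl]-4,5-bis(methoxymethoxy)-5,6-dihydro-2H-pyran-2-one | ClC/C=C(\C)CC/C=C(/C)[C@H]1OC(=O)C(CO[Si](C)(C)C(C)(C)C)=C(OCOC)[C@H]1OCOC | intermediate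
23 | (2Z,4S,5R,6Z,10E)-2-{[(tert-butyldimethylsilyl)oxy]methyl}-12-chloro-3,4-bis(methoxymethoxy)-6,10-dimethyldodeca-2,6,10-triene-1,5-diol | ClC/C=C(\C)CC/C=C(/C)[C@@H](O)[C@H](OCOC)/C(OCOC)=C(/CO[Si](C)(C)C(C)(C)C)CO | intermediate
24 | (3Z,5S,6R,7Z,11E)-3-{[(tert-butyldimethylsilyl)oxy]methyl}-4,5-bis(methoxymethoxy)-7,11-dimethyl-1-oxacyclotrideca-3,7,11-trien-6-ol | O1C/C=C(\C)CC/C=C(/C)[C@@H](O)[C@H](OCOC)/C(OCOC)=C(/CO[Si](C)(C)C(C)(C)C)C1 | intermediate
25 | (3Z,5S,6R,7Z,11E)-6-[(tert-butyldimethylsilyl)oxy]-3-{[(tert-butyldimethylsilyl)oxy]methyl}-4,5-bis(methoxymethoxy)-7,11-dimethyl-1-oxacyclotrideca-3,7,11-triene (precursor of the key step) | O1C/C=C(\C)CC/C=C(/C)[C@@H](O[Si](C)(C)C(C)(C)C)[C@H](OCOC)/C(OCOC)=C(/CO[Si](C)(C)C(C)(C)C)C1 | intermediate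
26 | (1S,2E,6Z,8R,9S,10R)-8-[(tert-butyldimethylsilyl)oxy]-10-{3-[(tert-butyldimethylsilyl)oxy]prop-1-en-2-yl}-9,10-bis(methoxymethoxy)-3,7-dimethylcyclodeca-2,6-dien-1-ol (product of the key step) | O[C@H]1/C=C(\C)CC/C=C(/C)[C@@H](O[Si](C)(C)C(C)(C)C)[C@H](OCOC)[C@]1(C(=C)CO[Si](C)(C)C(C)(C)C)OCOC | intermediate
27 | (1S,2E,6Z,8R,9S,10R)-8-[(tert-butyldimethylsilyl)oxy]-10-(3-hydroxyprop-1-en-2-yl)-9,10-bis(methoxymethoxy)-3,7-dimethylcyclodeca-2,6-dien-1-ol | O[C@H]1/C=C(\C)CC/C=C(/C)[C@@H](O[Si](C)(C)C(C)(C)C)[C@H](OCOC)[C@]1(C(=C)CO)OCOC | intermediate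
28 | 12-lactol of 29 (cyclic hemiacetal, both C12 epimers, not isolated) | C=C1C(O)O[C@H]2/C=C(\C)CC/C=C(/C)[C@@H](O[Si](C)(C)C(C)(C)C)[C@H](OCOC)[C@@]12OCOC | intermediate
29 | (1(10)Z,4E,6S,7R,8S,9R)-9-[(tert-butyldimethylsilyl)oxy]-7,8-bis(methoxymethoxy)germacra-1(10),4,11(13)-trien-12,6-olide | C=C1C(=O)O[C@H]2/C=C(\C)CC/C=C(/C)[C@@H](O[Si](C)(C)C(C)(C)C)[C@H](OCOC)[C@@]12OCOC | intermediate
30 | 7,8-bis(bromomethoxy) analogue of 29 (not isolated) | C=C1C(=O)O[C@H]2/C=C(\C)CC/C=C(/C)[C@@H](O[Si](C)(C)C(C)(C)C)[C@H](OCBr)[C@@]12OCBr | intermediate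
31 | (1(10)Z,4E,6S,7S,8S,9R)-9-[(tert-butyldimethylsilyl)oxy]-7,8-dihydroxygermacra-1(10),4,11(13)-trien-12,6-olide (same spatial arrangement as 29) | C=C1C(=O)O[C@H]2/C=C(\C)CC/C=C(/C)[C@@H](O[Si](C)(C)C(C)(C)C)[C@H](O)[C@@]12O | intermediate
32 | angelic acid, (2Z)-2-methylbut-2-enoic acid | C/C=C(/C)C(=O)O | starting material
33 | angelic 2,4,6-trichlorobenzoic anhydride (not isolated) | C/C=C(/C)C(=O)OC(=O)c1c(Cl)cc(Cl)cc1Cl | intermediate
34 | (1(10)Z,4E,6S,7R,8S,9R)-8-(angeloyloxy)-9-[(tert-butyldimethylsilyl)oxy]-7-hydroxygermacra-1(10),4,11(13)-trien-12,6-olide | C=C1C(=O)O[C@H]2/C=C(\C)CC/C=C(/C)[C@@H](O[Si](C)(C)C(C)(C)C)[C@H](OC(=O)/C(C)=C\C)[C@@]12O | intermediate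
35 | (1(10)Z,4E,6S,7R,8S,9R)-8-(angeloyloxy)-7,9-dihydroxygermacra-1(10),4,11(13)-trien-12,6-olide | C=C1C(=O)O[C@H]2/C=C(\C)CC/C=C(/C)[C@@H](O)[C@H](OC(=O)/C(C)=C\C)[C@@]12O | target

## Step count and least certain steps

Total: 23 steps. Longest linear sequence: 22 steps (steps 1 to 6 and 8 to 23, from geraniol 1); step 7 is a one-step side branch.

**Step 18 (proposed new method).**
- What may go wrong: lithiation guided by the acetal oxygens to C13 or C8 instead of C6, followed by the regioisomeric contraction onto C4 or by β-elimination. The shift onto the crowded, electron-rich C7 may be too slow, so that [1,2]-shift or simple reprotonation takes over. Exo/endo or facial control may be incomplete, which would erode the C6/C7 configuration.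
- Fallback (known chemistry): chromium-mediated intramolecular allylation of an aldehyde by a 2-(bromomethyl)acrylate, the established closure for medium-ring α-methylene lactones. It sets out from alcohol 21 and exchanges the roles of the two one-carbon arms on C11: the pyranone carbonyl becomes C12 and the silyloxymethyl carbon becomes C13. Oxidation of 21 with MnO2 gives the enal F1. HF·pyridine frees the hydroxymethyl lactone F2, and CBr4 with PPh3 gives the allylic bromide F3. CrCl2 in THF at high dilution adds the allylchromium through its γ-carbon C7 to the C6 aldehyde and closes the ten-membered ring as the hydroxy δ-lactone F4. Translactonization from O9 to O6 (catalytic 1,8-diazabicyclo[5.4.0]undec-7-ene) gives the 9-hydroxy γ-lactone F5, and silylation (t-BuMe2SiCl, imidazole) returns to the route at 29. The C6/C7 configuration would then depend on the cyclic allylation transition state and is not assured.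

**Step 11.**
- What may go wrong: enolization at C8 with E1cB loss of the C9 carboxylate, loss of silanolate from the ester enolate, or base-induced breakdown of the N-methoxy amide.
- Fallback: an intermolecular crossed Claisen in which C9 carries no leaving group. It sets out from 16 and returns at 19. Acid 17 is esterified to ethyl 3-[(tert-butyldimethylsilyl)oxy]propanoate F6. Amide 16 is silylated at O9 (Et3SiCl, imidazole) to the triethylsilyl ether F7. The lithium enolate of F6 acylates F7 at −78 °C to the β-keto ester F8. Cleavage of the triethylsilyl ether (HF·pyridine) and lactonization of the δ-hydroxy β-keto ester then give 19.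

**Step 16.**
- What may go wrong: oligomerization instead of ring closure, since neither chain end is pre-organized; E2 or SN2′ attack on the allylic chloride; ionization of the γ-alkoxy allylic alcohol while 23 is handled.
- Fallback: no second closure to the ether keeps the locked enol ether geometry. The route would therefore leave the ether approach at 21 by the allylation sequence given for step 18 (through F1 to F5) and return at 29.

**Step 21.**
- What may go wrong: capture of a bromomethyl ether by the neighbouring oxygen to give a cyclic 7,8-formal that does not hydrolyse on work-up; partial loss of the allylic silyl ether.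
- Fallback: acetal exchange in a protic trapping solvent followed by reprotection. It sets out from 29 and returns at 31. Cold HCl in methanol removes both acetals and the silyl ether to give the 7,8,9-triol F9. Selective silylation of the less hindered allylic C9 hydroxyl (t-BuMe2SiCl, imidazole) in the presence of the neopentyl-type C8 hydroxyl then gives 31. The acid must be kept cold to avoid transannular cyclization.

**Step 22.**
- What may go wrong: isomerization of the angeloyl unit to tigloyl during activation, or during slow acylation of the hindered hydroxyl.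
- Fallback: the Z alkene is built on the molecule instead of being transferred. It sets out from 31 and returns at 34. Phosphonate 6 is saponified to 2-[bis(2,2,2-trifluoroethoxy)phosphoryl]propanoic acid F10. Carbodiimide esterification of 31 at O8 gives the phosphonate ester F11, and Still–Gennari olefination with acetaldehyde (KN(SiMe3)2, 18-crown-6, −78 °C) gives 34.

## Further compounds

F1 | step 18 | (5S,6R)-3-{[(tert-butyldimethylsilyl)oxy]methyl}-4,5-bis(methoxymethoxy)-6-[(2Z,6E)-6-methyl-8-oxoocta-2,6-dien-2-yl]-5,6-dihydro-2H-pyran-2-one | O=C/C=C(\C)CC/C=C(/C)[C@H]1OC(=O)C(CO[Si](C)(C)C(C)(C)C)=C(OCOC)[C@H]1OCOC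
F2 | step 18 | (5S,6R)-3-(hydroxymethyl)-4,5-bis(methoxymethoxy)-6-[(2Z,6E)-6-methyl-8-oxoocta-2,6-dien-2-yl]-5,6-dihydro-2H-pyran-2-one | O=C/C=C(\C)CC/C=C(/C)[C@H]1OC(=O)C(CO)=C(OCOC)[C@H]1OCOC
F3 | step 18 | (5S,6R)-3-(bromomethyl)-4,5-bis(methoxymethoxy)-6-[(2Z,6E)-6-methyl-8-oxoocta-2,6-dien-2-yl]-5,6-dihydro-2H-pyran-2-one | O=C/C=C(\C)CC/C=C(/C)[C@H]1OC(=O)C(CBr)=C(OCOC)[C@H]1OCOC
F4 | step 18 | (1(10)Z,4E,6S,7R,8S,9R)-6-hydroxy-7,8-bis(methoxymethoxy)germacra-1(10),4,11(13)-trien-12,9-olide (α-methylene δ-lactone) | O[C@H]1/C=C(\C)CC/C=C(/C)[C@H]2OC(=O)C(=C)[C@]1(OCOC)[C@H]2OCOC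
F5 | step 18 | (1(10)Z,4E,6S,7R,8S,9R)-9-hydroxy-7,8-bis(methoxymethoxy)germacra-1(10),4,11(13)-trien-12,6-olide | C=C1C(=O)O[C@H]2/C=C(\C)CC/C=C(/C)[C@@H](O)[C@H](OCOC)[C@@]12OCOC
F6 | step 11 | ethyl 3-[(tert-butyldimethylsilyl)oxy]propanoate | CCOC(=O)CCO[Si](C)(C)C(C)(C)C
F7 | step 11 | (2S,3R,4Z,8E)-N-methoxy-10-[(4-methoxybenzyl)oxy]-2-(methoxymethoxy)-N,4,8-trimethyl-3-[(triethylsilyl)oxy]deca-4,8-dienamide | COc1ccc(COC/C=C(\C)CC/C=C(/C)[C@@H](O[Si](CC)(CC)CC)[C@H](OCOC)C(=O)N(C)OC)cc1
F8 | step 11 | ethyl (4S,5R,6Z,10E)-2-{[(tert-butyldimethylsilyl)oxy]methyl}-12-[(4-methoxybenzyl)oxy]-4-(methoxymethoxy)-6,10-dimethyl-3-oxo-5-[(triethylsilyl)oxy]dodeca-6,10-dienoate (both C2 epimers) | COc1ccc(COC/C=C(\C)CC/C=C(/C)[C@@H](O[Si](CC)(CC)CC)[C@H](OCOC)C(=O)C(CO[Si](C)(C)C(C)(C)C)C(=O)OCC)cc1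
F0 | step 16 | none | none
F9 | step 21 | (1(10)Z,4E,6S,7S,8S,9R)-7,8,9-trihydroxygermacra-1(10),4,11(13)-trien-12,6-olide | C=C1C(=O)O[C@H]2/C=C(\C)CC/C=C(/C)[C@@H](O)[C@H](O)[C@@]12O
F10 | step 22 | 2-[bis(2,2,2-trifluoroethoxy)phosphoryl]propanoic acid | CC(C(=O)O)P(=O)(OCC(F)(F)F)OCC(F)(F)F
F11 | step 22 | 8-O-{2-[bis(2,2,2-trifluoroethoxy)phosphoryl]propanoyl} ester of 31 | C=C1C(=O)O[C@H]2/C=C(\C)CC/C=C(/C)[C@@H](O[Si](C)(C)C(C)(C)C)[C@H](OC(=O)C(C)P(=O)(OCC(F)(F)F)OCC(F)(F)F)[C@@]12O
A1 | alternative 1 | 9-O-triethylsilyl ether of the target | C=C1C(=O)O[C@H]2/C=C(\C)CC/C=C(/C)[C@@H](O[Si](CC)(CC)CC)[C@H](OC(=O)/C(C)=C\C)[C@@]12O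
A2 | alternative 1 | ten-membered C7 ketone with 6-O-acryloyl, 8-O-angeloyl and 9-O-triethylsilyl groups | C=CC(=O)O[C@H]1/C=C(\C)CC/C=C(/C)[C@@H](O[Si](CC)(CC)CC)[C@H](OC(=O)/C(C)=C\C)C1=O
A3 | alternative 2 | (1(10)Z,4E)-8-(tert-butyldimethylsilyloxy)-7-(4-methoxybenzyloxy)-6-(triethylsilyloxy)germacra-1(10),4-dien-9-one | CC[Si](CC)(CC)O[C@H]1/C=C(\C)CC/C=C(/C)C(=O)[C@H](O[Si](C)(C)C(C)(C)C)[C@@H]1OCc2ccc(OC)cc2
A4 | alternative 2 | cis,anti,cis-tricyclo[4.4.0.0(2,5)]decanone with the same three ethers and two ring-fusion methyl groups (one ring-fusion diastereomer shown) | C[C@]12C(=O)[C@H](O[Si](C)(C)C(C)(C)C)[C@H](OCc3ccc(OC)cc3)[C@@H](O[Si](CC)(CC)CC)[C@H]1[C@]4(C)CC[C@H]24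
A5 | alternative 3 | ten-membered carbocycle with free C7 hydroxyl, 6-O-triethylsilyl, 8-O-(4-methoxybenzyl), 9-O-TBS and the 3-(triethylsilyloxy)prop-1-en-2-yl group on C7 | CC[Si](CC)(CC)O[C@H]1/C=C(\C)CC/C=C(/C)[C@@H](O[Si](C)(C)C(C)(C)C)[C@H](OCc2ccc(OC)cc2)[C@@]1(O)C(=C)CO[Si](CC)(CC)CC
A6 | alternative 3 | open-chain Z vinyl iodide with terminal 1,3-diene, seco form of A5 at C1–C2 | C=C/C(C)=C/[C@H](O[Si](CC)(CC)CC)[C@](O)(C(=C)CO[Si](CC)(CC)CC)[C@@H](OCc1ccc(OC)cc1)[C@H](O[Si](C)(C)C(C)(C)C)/C(C)=C\I
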